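**Retrosynthetic overview**

1. Labels (elemanolide numbering): vinyl C1=C2 on quaternary C10; C5 carries C4(=C3H2)C15H2OH; lactone is O–C6 / C7–C11(C13)–C12; the side-chain ester sits on O8. Target ⇐ acetonide hydrolysis ⇐ SeO2 hydroxylation at C15 ⇐ esterification of hydroxy lactone 18 with acrylic acid 24 (from an L-malic acid derivative).
2. Both rings are made in one operation from acyclic aldehyde 15: a SmI2 ketyl–enoate cyclization joins C6 (aldehyde carbon) to C7 (enoate β-carbon) and closes the carbocycle first, then the new C6 alkoxide closes the γ-lactone.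
3. 15 ⇐ acid 13 ⇐ enantioselective boron-enolate Ireland–Claisen rearrangement of allylic ester 11 (C5–C10 bond, quaternary C10 with its vinyl group).
4. 11 ⇐ 3-methylbut-3-enoic acid + allylic alcohol 9 ⇐ cross-metathesis and ester reduction of aldol 5 ⇐ asymmetric vinylogous Mukaiyama aldol of acrolein with silyl dienolate 3 (sets C8).

Assumption: the (S,S) bromoborane of step 7 and the chosen antipode of the bis-phosphoramide of step 2 are taken to give the configurations drawn; if either induces the opposite sense its enantiomer is used, and these recoverable chiral reagents are not counted as steps.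

**Route**

Step 1
Reactants: 1 methyl 3-methylbut-2-enoate
Product: 3 tert-butyl{[(1Z)-1-methoxy-3-methylbuta-1,3-dien-1-yl]oxy}dimethylsilane, via lithium dienolate 2 (not isolated)
Conditions: LiN(i-Pr)2, THF, −78 °C; then t-BuMe2SiCl, DMPU, −78 °C to rt
Reagents that add atoms: tert-butyldimethylsilyl chloride, CC(C)(C)[Si](C)(C)Cl
Why: γ-Deprotonation of the senecioate and O-silylation of the extended enolate give the silyl dienol ether needed as the vinylogous nucleophile.

Step 2
Reactants: 3 silyl dienol ether; 4 acrolein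
Product: 5 methyl (2E,5R)-5-hydroxy-3-methylhepta-2,6-dienoate
Conditions: SiCl4 (1.1 equiv), chiral binaphthyldiamine-derived bis-phosphoramide (5 mol %), CH2Cl2, −78 °C; aq. NaHCO3
Reagents that add atoms: none
Why: Lewis-base-catalysed vinylogous Mukaiyama aldol addition in which the dienolate attacks the aldehyde carbonyl through its γ-carbon and the chiral chlorosilyl cation complex blocks one aldehyde face, setting C8 (R) and leaving the (E)-enoate.

Step 3
Reactants: 5 aldol adduct
Product: 6 methyl (2E,5R)-5-[(tert-butyldimethylsilyl)oxy]-3-methylhepta-2,6-dienoate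
Conditions: t-BuMe2SiCl, imidazole, DMF, rt
Reagents that add atoms: tert-butyldimethylsilyl chloride, CC(C)(C)[Si](C)(C)Cl
Why: Standard silylation protects O8 through the hydride, borane and base steps that follow, and no stereocenter is touched.

Step 4
Reactants: 6 silyl ether ester
Product: 7 (2E,5R)-5-[(tert-butyldimethylsilyl)oxy]-3-methylhepta-2,6-dien-1-ol
Conditions: i-Bu2AlH (2.2 equiv), CH2Cl2, −78 °C; aq. KNaC4H4O6
Reagents that add atoms: none
Why: 1,2-Reduction of the only ester gives the (E)-allylic alcohol without changing alkene geometry or C8.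

Step 5
Reactants: 7 allylic alcohol; 8 methyl methacrylate (10 equiv)
Product: 9 methyl (2E,4R,6E)-4-[(tert-butyldimethylsilyl)oxy]-8-hydroxy-2,6-dimethylocta-2,6-dienoate
Conditions: second-generation Hoveyda–Grubbs catalyst (5 mol %), CH2Cl2, 40 °C
Reagents that add atoms: none
Why: Olefin cross-metathesis engages only the terminal vinyl group (the trisubstituted alkene is inert) and gives the more stable (E)-2-methyl-enoate with loss of ethylene, done before a second vinyl group exists so that ring-closing metathesis cannot compete.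

Step 6
Reactants: 9 hydroxy enoate; 10 3-methylbut-3-enoic acid
Product: 11 methyl (2E,4R,6E)-4-[(tert-butyldimethylsilyl)oxy]-2,6-dimethyl-8-[(3-methylbut-3-enoyl)oxy]octa-2,6-dienoate
Conditions: DCC, DMAP (5 mol %), CH2Cl2, −20 to 0 °C
Reagents that add atoms: none
Why: Steglich esterification of the primary allylic alcohol, run cold with little DMAP so the β,γ-double bond of the acid does not move into conjugation.

Step 7
Reactants: 11 allylic ester
Product: 13 (2R,3R,5R,6E)-5-[(tert-butyldimethylsilyl)oxy]-3-ethenyl-8-methoxy-3,7-dimethyl-8-oxo-2-(prop-1-en-2-yl)oct-6-enoic acid, via boron ketene acetal 12 (not isolated)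
Conditions: N,N'-[(1S,2S)-1,2-diphenylethane-1,2-diyl]bis[3,5-bis(trifluoromethyl)benzenesulfonamide] + BBr3, CH2Cl2 (HBr removed in vacuo); then 11, Et3N, toluene–hexane, −78 °C; then 4 °C to rt; aqueous work-up
Reagents that add atoms: none
Why: Enantioselective Ireland–Claisen rearrangement in which the E(O) boron enolate reacts through a chair with C9 equatorial (E-allyl unit) and the isopropenyl group axial, forming C5–C10 with the elemane relative configuration, while the C2-symmetric diazaborolidine selects the chair enantiomer and so fixes C5 and C10 independently of remote C8.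

Step 8
Reactants: 13 acid
Product: 15 methyl (2E,4R,6R,7R)-4-[(tert-butyldimethylsilyl)oxy]-6-ethenyl-7-formyl-2,6,8-trimethylnona-2,8-dienoate, via acid chloride 14 (not isolated)
Conditions: 1-chloro-N,N,2-trimethylprop-1-en-1-amine, CH2Cl2, 0 °C; then LiAlH(Ot-Bu)3 (1.05 equiv), THF, −78 °C
Reagents that add atoms: none
Why: Neutral acid chloride formation avoids C5 epimerization and the hindered alkoxyaluminate then performs a partial acyl chloride reduction that stops at the aldehyde and leaves the methyl enoate untouched.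

Step 9
Reactants: 15 aldehyde
Product: 17 (3R,3aR,4R,6R,7R,7aS)-4-[(tert-butyldimethylsilyl)oxy]-6-ethenyl-3,6-dimethyl-7-(prop-1-en-2-yl)hexahydro-1-benzofuran-2(3H)-one, via hydroxy ester 16 (not isolated)
Conditions: SmI2 (2.5 equiv), t-BuOH (2 equiv), THF (0.01 M), −78 to 0 °C; aq. NH4Cl; then KOt-Bu (0.2 equiv), THF, 0 °C to rt
Reagents that add atoms: none
Why: SmI2 ketyl–olefin 6-exo cyclization through a chair with isopropenyl, silyloxy and vinyl groups equatorial (C10 methyl axial) and the ketyl oxygen anti to the enoate gives the all-equatorial 6,7-trans ring, after which the C6 alkoxide closes the trans-lactone and the base equilibrates C11 to the more stable epimer (methyl cis to H7, away from C8).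

Step 10
Reactants: 17 silyl lactone
Product: 18 (3R,3aS,4R,6R,7R,7aS)-6-ethenyl-4-hydroxy-3,6-dimethyl-7-(prop-1-en-2-yl)hexahydro-1-benzofuran-2(3H)-one
Conditions: HF·pyridine, THF/pyridine, 0 °C to rt
Reagents that add atoms: none
Why: Fluoride desilylation under mildly acidic conditions frees O8 without base-induced migration of the lactone to O8.

Step 11
Reactants: 19 methyl [(4S)-2,2-dimethyl-1,3-dioxolan-4-yl]acetate
Product: 23 methyl 2-[(4S)-2,2-dimethyl-1,3-dioxolan-4-yl]prop-2-enoate, via lithium enolate 20 (not isolated), via Mannich base 21 (not isolated), via ammonium iodide 22 (not isolated)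
Conditions: LiN(i-Pr)2, THF, −78 °C; Me2N=CH2 iodide, −78 to 0 °C; MeI, MeOH, rt; aq. NaHCO3, CH2Cl2
Reagents that add atoms: N,N-dimethylmethyleneiminium iodide, C=[N+](C)C.[I-]
Why: Mannich aminomethylation of the ester enolate, N-quaternization and E1cB elimination install the α-methylene group, and the dioxolane stereocenter from L-malic acid is not deprotonated.

Step 12
Reactants: 23 acrylate ester
Product: 24 2-[(4S)-2,2-dimethyl-1,3-dioxolan-4-yl]prop-2-enoic acid
Conditions: LiOH, THF/H2O, 0 °C; then cold dilute HCl to pH 4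
Reagents that add atoms: lithium hydroxide, [Li+].[OH-]
Why: Saponification of the methyl ester at 0 °C, with brief mild acidification so the acetonide survives.

Step 13
Reactants: 18 hydroxy lactone; 24 acrylic acid
Product: 25 (3R,3aS,4R,6R,7R,7aS)-6-ethenyl-3,6-dimethyl-2-oxo-7-(prop-1-en-2-yl)octahydro-1-benzofuran-4-yl 2-[(4S)-2,2-dimethyl-1,3-dioxolan-4-yl]prop-2-enoate
Conditions: DCC, DMAP (0.2 equiv), CH2Cl2, 0 °C to rt
Reagents that add atoms: none
Why: Steglich esterification of the equatorial secondary 8-OH, with retention at C8 because only the O–H bond is broken.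

Step 14
Reactants: 25 ester
Product: 26 (3R,3aS,4R,6R,7S,7aS)-6-ethenyl-7-(3-hydroxyprop-1-en-2-yl)-3,6-dimethyl-2-oxooctahydro-1-benzofuran-4-yl 2-[(4S)-2,2-dimethyl-1,3-dioxolan-4-yl]prop-2-enoate
Conditions: SeO2 (0.5 equiv), t-BuOOH (3 equiv), CH2Cl2, rt
Reagents that add atoms: tert-butyl hydroperoxide, CC(C)(C)OO (oxygen delivered through selenium dioxide, O=[Se]=O)
Why: Riley allylic oxidation (ene reaction then [2,3]-shift) acts only on the isopropenyl group, the sole electron-rich alkene with allylic C–H, and at its methyl rather than the hindered ring methine.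

Step 15
Reactants: 26 acetonide
Product: 27 (3R,3aS,4R,6R,7S,7aS)-6-ethenyl-7-(3-hydroxyprop-1-en-2-yl)-3,6-dimethyl-2-oxooctahydro-1-benzofuran-4-yl (3S)-3,4-dihydroxy-2-methylidenebutanoate (target)
Conditions: AcOH/H2O (4:1), 35 °C
Reagents that add atoms: none
Why: Mild acid-catalysed acetonide hydrolysis releases the diol without disturbing the esters, lactone or allylic alcohol.

**Compound list**

1 | methyl 3-methylbut-2-enoate | COC(=O)C=C(C)C | starting material
2 | lithium (1E)-1-methoxy-3-methylbuta-1,3-dien-1-olate | [Li+].CO/C(=C/C(C)=C)[O-] | intermediate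
3 | tert-butyl{[(1Z)-1-methoxy-3-methylbuta-1,3-dien-1-yl]oxy}dimethylsilane | CO/C(=C/C(C)=C)O[Si](C)(C)C(C)(C)C | intermediate
4 | acrolein (prop-2-enal) | C=CC=O | starting material
5 | methyl (2E,5R)-5-hydroxy-3-methylhepta-2,6-dienoate | COC(=O)/C=C(C)/C[C@@H](O)C=C | intermediate
6 | methyl (2E,5R)-5-[(tert-butyldimethylsilyl)oxy]-3-methylhepta-2,6-dienoate | COC(=O)/C=C(C)/C[C@@H](O[Si](C)(C)C(C)(C)C)C=C | intermediate
7 | (2E,5R)-5-[(tert-butyldimethylsilyl)oxy]-3-methylhepta-2,6-dien-1-ol | OC/C=C(C)/C[C@@H](O[Si](C)(C)C(C)(C)C)C=C | intermediate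
8 | methyl methacrylate | C=C(C)C(=O)OC | starting material
9 | methyl (2E,4R,6E)-4-[(tert-butyldimethylsilyl)oxy]-8-hydroxy-2,6-dimethylocta-2,6-dienoate | OC/C=C(C)/C[C@@H](O[Si](C)(C)C(C)(C)C)/C=C(\C)C(=O)OC | intermediate
10 | 3-methylbut-3-enoic acid | C=C(C)CC(=O)O | starting material
11 | methyl (2E,4R,6E)-4-[(tert-butyldimethylsilyl)oxy]-2,6-dimethyl-8-[(3-methylbut-3-enoyl)oxy]octa-2,6-dienoate | C=C(C)CC(=O)OC/C=C(C)/C[C@@H](O[Si](C)(C)C(C)(C)C)/C=C(\C)C(=O)OC | intermediate
12 | E(O) boron ketene acetal of 11, boron held in the (4S,5S)-1,3-bis{[3,5-bis(trifluoromethyl)phenyl]sulfonyl}-4,5-diphenyl-1,3,2-diazaborolidine ring | C=C(C)/C=C(/OB1N(S(=O)(=O)c2cc(cc(c2)C(F)(F)F)C(F)(F)F)[C@@H](c2ccccc2)[C@H](c2ccccc2)N1S(=O)(=O)c1cc(cc(c1)C(F)(F)F)C(F)(F)F)OC/C=C(C)/C[C@@H](O[Si](C)(C)C(C)(C)C)/C=C(\C)C(=O)OC | intermediate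
13 | (2R,3R,5R,6E)-5-[(tert-butyldimethylsilyl)oxy]-3-ethenyl-8-methoxy-3,7-dimethyl-8-oxo-2-(prop-1-en-2-yl)oct-6-enoic acid | OC(=O)[C@H](C(C)=C)[C@@](C)(C=C)C[C@@H](O[Si](C)(C)C(C)(C)C)/C=C(\C)C(=O)OC | intermediate
14 | methyl (2E,4R,6R,7R)-4-[(tert-butyldimethylsilyl)oxy]-7-(chlorocarbonyl)-6-ethenyl-2,6,8-trimethylnona-2,8-dienoate | ClC(=O)[C@H](C(C)=C)[C@@](C)(C=C)C[C@@H](O[Si](C)(C)C(C)(C)C)/C=C(\C)C(=O)OC | intermediate
15 | methyl (2E,4R,6R,7R)-4-[(tert-butyldimethylsilyl)oxy]-6-ethenyl-7-formyl-2,6,8-trimethylnona-2,8-dienoate | O=C[C@H](C(C)=C)[C@@](C)(C=C)C[C@@H](O[Si](C)(C)C(C)(C)C)/C=C(\C)C(=O)OC | intermediate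
16 | methyl (2RS)-2-[(1R,2S,3R,4R,6R)-6-[(tert-butyldimethylsilyl)oxy]-4-ethenyl-2-hydroxy-4-methyl-3-(prop-1-en-2-yl)cyclohexyl]propanoate | C=C[C@@]1(C)C[C@@H](O[Si](C)(C)C(C)(C)C)[C@H](C(C)C(=O)OC)[C@@H](O)[C@@H]1C(C)=C | intermediate
17 | (3R,3aR,4R,6R,7R,7aS)-4-[(tert-butyldimethylsilyl)oxy]-6-ethenyl-3,6-dimethyl-7-(prop-1-en-2-yl)hexahydro-1-benzofuran-2(3H)-one | C=C[C@@]1(C)C[C@@H](O[Si](C)(C)C(C)(C)C)[C@H]2[C@@H](OC(=O)[C@@H]2C)[C@@H]1C(C)=C | intermediate
18 | (3R,3aS,4R,6R,7R,7aS)-6-ethenyl-4-hydroxy-3,6-dimethyl-7-(prop-1-en-2-yl)hexahydro-1-benzofuran-2(3H)-one | C=C[C@@]1(C)C[C@@H](O)[C@H]2[C@@H](OC(=O)[C@@H]2C)[C@@H]1C(C)=C | intermediate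
19 | methyl [(4S)-2,2-dimethyl-1,3-dioxolan-4-yl]acetate | COC(=O)C[C@H]1COC(C)(C)O1 | starting material
20 | lithium enolate of 19 | [Li+].COC([O-])=C[C@H]1COC(C)(C)O1 | intermediate
21 | methyl 3-(dimethylamino)-2-[(4S)-2,2-dimethyl-1,3-dioxolan-4-yl]propanoate (both C2 epimers) | COC(=O)C(CN(C)C)[C@H]1COC(C)(C)O1 | intermediate
22 | {2-[(4S)-2,2-dimethyl-1,3-dioxolan-4-yl]-3-methoxy-3-oxopropyl}trimethylammonium iodide (both C2 epimers) | [I-].COC(=O)C(C[N+](C)(C)C)[C@H]1COC(C)(C)O1 | intermediate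
23 | methyl 2-[(4S)-2,2-dimethyl-1,3-dioxolan-4-yl]prop-2-enoate | COC(=O)C(=C)[C@H]1COC(C)(C)O1 | intermediate
24 | 2-[(4S)-2,2-dimethyl-1,3-dioxolan-4-yl]prop-2-enoic acid | OC(=O)C(=C)[C@H]1COC(C)(C)O1 | intermediate
25 | (3R,3aS,4R,6R,7R,7aS)-6-ethenyl-3,6-dimethyl-2-oxo-7-(prop-1-en-2-yl)octahydro-1-benzofuran-4-yl 2-[(4S)-2,2-dimethyl-1,3-dioxolan-4-yl]prop-2-enoate | C=C[C@@]1(C)C[C@@H](OC(=O)C(=C)[C@H]3COC(C)(C)O3)[C@H]2[C@@H](OC(=O)[C@@H]2C)[C@@H]1C(C)=C | intermediate
26 | (3R,3aS,4R,6R,7S,7aS)-6-ethenyl-7-(3-hydroxyprop-1-en-2-yl)-3,6-dimethyl-2-oxooctahydro-1-benzofuran-4-yl 2-[(4S)-2,2-dimethyl-1,3-dioxolan-4-yl]prop-2-enoate | C=C[C@@]1(C)C[C@@H](OC(=O)C(=C)[C@H]3COC(C)(C)O3)[C@H]2[C@@H](OC(=O)[C@@H]2C)[C@@H]1C(=C)CO | intermediate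
27 | (3R,3aS,4R,6R,7S,7aS)-6-ethenyl-7-(3-hydroxyprop-1-en-2-yl)-3,6-dimethyl-2-oxooctahydro-1-benzofuran-4-yl (3S)-3,4-dihydroxy-2-methylidenebutanoate | C=C[C@@]1(C)C[C@@H](OC(=O)C(=C)[C@H](O)CO)[C@H]2[C@@H](OC(=O)[C@@H]2C)[C@@H]1C(=C)CO | target

**Step count and risks**

Total steps: 15 (13 on the main line, 2 for the side-chain acid). Longest linear sequence: 13 steps (1 → 3 → 5 → 6 → 7 → 9 → 11 → 13 → 15 → 17 → 18 → 25 → 26 → 27).

Most likely to fail:

- **Step 7 (enantioselective Ireland–Claisen).** The risks are enolate geometry with a β,γ-unsaturated ester, a slow rearrangement to a quaternary carbon, and reagent tolerance of the enoate and silyl ether. Fallback: setting out from 11, enolize with LiN(SiMe3)2 in the presence of Me3SiCl (THF, −78 °C to rt) to give the trimethylsilyl ketene acetal F1. This rearranges without a chiral reagent and, after mild acid work-up, gives acid 13 together with its (2S,3S,5R) diastereomer F2 in roughly equal amounts. The two are separated by chromatography and the route is rejoined at 13.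

- **Step 9 (SmI2 ketyl–enoate cyclization).** The risks are competing reduction or γ-elimination of the silyloxy enoate, pinacol coupling, and the C6/C7 selectivity. Fallback: setting out from 15, use a tin-mediated radical chain instead (n-Bu3SnH, AIBN, benzene, 80 °C, slow addition). The neutral O-stannyl ketyl adds reversibly to the enoate and funnels to the all-equatorial trans product, the O-tributylstannyl ether of 16 F3. Aqueous KF work-up gives hydroxy ester 16, where the route is rejoined (KOt-Bu lactonization and C11 equilibration to 17).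

- **Step 14 (SeO2 allylic hydroxylation).** The risks are low conversion, over-oxidation to the enal, and attack at the C5 methine. Fallback: setting out from 25, carry out an ene-type chlorination of the isopropenyl group (Ca(OCl)2, solid CO2, CH2Cl2/H2O, 0 °C) to give the allylic chloride F4. Displacement with HCO2Na (cat. n-Bu4NI, DMF, 40 °C) gives the allylic formate F5, and selective formate methanolysis (NaHCO3, MeOH, 0 °C) returns to the route at 26.

**Further compounds**

F1 | step 7 | trimethylsilyl ketene acetal of 11 (E(O) geometry) | C=C(C)/C=C(/O[Si](C)(C)C)OC/C=C(C)/C[C@@H](O[Si](C)(C)C(C)(C)C)/C=C(\C)C(=O)OC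
F2 | step 7 | (2S,3S,5R,6E)-5-[(tert-butyldimethylsilyl)oxy]-3-ethenyl-8-methoxy-3,7-dimethyl-8-oxo-2-(prop-1-en-2-yl)oct-6-enoic acid | OC(=O)[C@@H](C(C)=C)[C@](C)(C=C)C[C@@H](O[Si](C)(C)C(C)(C)C)/C=C(\C)C(=O)OC
F3 | step 9 | O-tributylstannyl ether of 16 | C=C[C@@]1(C)C[C@@H](O[Si](C)(C)C(C)(C)C)[C@H](C(C)C(=O)OC)[C@@H](O[Sn](CCCC)(CCCC)CCCC)[C@@H]1C(C)=C
F4 | step 14 | (3R,3aS,4R,6R,7S,7aS)-7-(3-chloroprop-1-en-2-yl)-6-ethenyl-3,6-dimethyl-2-oxooctahydro-1-benzofuran-4-yl 2-[(4S)-2,2-dimethyl-1,3-dioxolan-4-yl]prop-2-enoate | C=C[C@@]1(C)C[C@@H](OC(=O)C(=C)[C@H]3COC(C)(C)O3)[C@H]2[C@@H](OC(=O)[C@@H]2C)[C@@H]1C(=C)CCl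
F5 | step 14 | (3R,3aS,4R,6R,7S,7aS)-6-ethenyl-7-[3-(formyloxy)prop-1-en-2-yl]-3,6-dimethyl-2-oxooctahydro-1-benzofuran-4-yl 2-[(4S)-2,2-dimethyl-1,3-dioxolan-4-yl]prop-2-enoate | C=C[C@@]1(C)C[C@@H](OC(=O)C(=C)[C@H]3COC(C)(C)O3)[C@H]2[C@@H](OC(=O)[C@@H]2C)[C@@H]1C(=C)COC=O
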